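## Retrosynthetic overview

1. The hydroxyquinone comes last, by oxidative demethylation of a 11,14-dimethoxy-12-silyloxy arene; the C1 alcohol comes from 1,2-reduction of a C1 enone; the enol lactone comes from the C19 acid and the C6 ketone of a tetracyclic diketo ester.
2. That tetracycle is made in one pot from a monocyclic 4-hydroxycyclohept-2-enone. C4 shifts from C6 to C5, so ring A (C1–C5, C10) arises from the seven-membered ring C4–C6–C5–C10–C1–C2–C3 by loss of C6. The C10 enamine then closes ring B on the aryl aldehyde carbon C20.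
3. Enabling feature: the vinylogous α-ketol O–C6–C5=C10–C1=O inside the seven-membered ring, with the C4–C6 bond allylic to the enone and C4 fully substituted, plus an ortho-formylbenzyl group (C7, C8, C9, C20) on C6 placed to trap C10.
4. The hydroxy enone comes from singlet oxygen/Kornblum–DeLaMare on a 2-benzylcyclohepta-1,3-diene. The diene comes from Negishi coupling of a dienyl triflate (from a cycloheptanone β-keto ester, C4 set by auxiliary-controlled methylation) with a benzylzinc reagent (ring C, from 2,5-dimethoxy-4-methylbenzaldehyde).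
5. Ring order: ring C and the seven-membered carbocycle are bought; rings A and B form together in the key step; then the lactone; then the quinone.

Key step: step 15

Remark: atoms carry icetexane numbers (ring A: C1–C5, C10; ring B: C5, C6, C7, C8, C9, C20, C10; ring C: C8, C9, C11–C14; C18 methyl and C19 carboxyl carbon on C4). The C6 carbinol of 24 and 25 is drawn as the epimer expected from oxygen attack anti to the ester. C6 becomes a carbonyl in step 15, so the other epimer serves equally. C5 of 26–29 is drawn 5R but is epimerisable until step 16.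

## Route

Step 1
Reactants: 1 methyl 2-oxocycloheptane-1-carboxylate; 2 (4-methoxyphenyl)methanol
Product: 3 4-methoxybenzyl 2-oxocycloheptane-1-carboxylate
Conditions: DMAP (cat.), PhMe, reflux, MeOH distilled off
Reagents that add atoms: none
Why: Thermal transesterification of a β-keto ester (through the acylketene) is driven by removal of methanol, and the 4-methoxybenzyl (PMB) ester is chosen because it survives steps 2–15 and is cleaved by acid in step 16.

Step 2
Reactants: 3 4-methoxybenzyl 2-oxocycloheptane-1-carboxylate; 4 tert-butyl D-valinate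
Product: 5 4-methoxybenzyl 2-{[(2R)-1-tert-butoxy-3-methyl-1-oxobutan-2-yl]amino}cyclohept-1-ene-1-carboxylate
Conditions: TsOH·H2O (cat.), PhH, reflux, Dean–Stark
Reagents that add atoms: none
Why: Acid-catalysed condensation of the amine with the ketone of the β-keto ester gives the hydrogen-bonded enamino ester (vinylogous carbamate), with azeotropic removal of water driving it to completion.

Step 3
Reactants: 5 enamino ester
Product: 7 4-methoxybenzyl (1S)-1-methyl-2-oxocycloheptane-1-carboxylate, via methylated imine 6 (not isolated)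
Conditions: LiN(iPr)2, PhMe, −78 °C; HMPA, MeI, −78 → −40 °C; then 1 M HCl, THF, rt
Reagents that add atoms: iodomethane (CI); water (O)
Why: Asymmetric alkylation of a chiral lithio-enamine: lithium is chelated by the valine ester carbonyl, and MeI enters the Re face to set the quaternary C4 as (S), the sense depending on the cation-coordinating additive (tert-butyl L-valinate is used instead if the opposite sense is found), and mild acid hydrolysis of imine 6 releases the ketone and the auxiliary.

Step 4
Reactants: 7 4-methoxybenzyl (1S)-1-methyl-2-oxocycloheptane-1-carboxylate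
Product: 8 4-methoxybenzyl (1S)-1-methyl-2-oxocyclohept-3-ene-1-carboxylate
Conditions: IBX, 4-methoxypyridine N-oxide, DMSO, rt
Reagents that add atoms: none
Why: IBX dehydrogenation of a ketone through its enol is regiospecific here because C4 is quaternary and only C5 carries α-hydrogens, so the C5=C10 enone should form.

Step 5
Reactants: 8 enone
Product: 9 4-methoxybenzyl (1S)-1-methyl-2-(trifluoromethanesulfonyloxy)cyclohepta-2,4-diene-1-carboxylate
Conditions: KN(SiMe3)2, THF, −78 °C; PhNTf2, −78 → 0 °C
Reagents that add atoms: N-phenylbis(trifluoromethanesulfonimide) (O=S(=O)(N(c1ccccc1)S(=O)(=O)C(F)(F)F)C(F)(F)F)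
Why: With the α′ position blocked, the amide base removes a γ-hydrogen (C1) to give the extended dienolate, which is O-sulfonylated to the 2-triflyloxy-1,3-diene.

Step 6
Reactants: 10 2,5-dimethoxy-4-methylbenzaldehyde
Product: 12 2,5-dimethoxy-4-methylphenol, via aryl formate 11 (not isolated)
Conditions: mCPBA, CH2Cl2, 0 °C → rt; then K2CO3 (cat.), MeOH, rt
Reagents that add atoms: 3-chloroperoxybenzoic acid (OOC(=O)c1cccc(Cl)c1)
Why: Baeyer–Villiger (Dakin-type) oxidation of an electron-rich benzaldehyde moves the aryl group to oxygen, and methanolysis of formate 11 gives the phenol whose oxygen becomes the C12 oxygen.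

Step 7
Reactants: 12 2,5-dimethoxy-4-methylphenol
Product: 13 1,4-dimethoxy-2-(methoxymethoxy)-5-methylbenzene
Conditions: MOMCl, iPr2NEt, CH2Cl2, 0 °C → rt
Reagents that add atoms: chloromethyl methyl ether (COCCl)
Why: Standard O-alkylation of the phenol installs the MOM ether that directs the metalation of the next step.

Step 8
Reactants: 13 MOM ether
Product: 15 2-[3,6-dimethoxy-2-(methoxymethoxy)-5-methylphenyl]propan-2-ol, via aryllithium 14 (not isolated)
Conditions: n-BuLi, THF, 0 °C; acetone, −78 °C → rt; H2O
Reagents that add atoms: acetone (CC(C)=O)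
Why: Directed ortho-metalation occurs at the ring position flanked by the OMOM and OMe groups (C13), and the aryllithium adds to acetone.

Step 9
Reactants: 15 tertiary benzylic alcohol
Product: 16 3,6-dimethoxy-4-methyl-2-(propan-2-yl)phenol
Conditions: Et3SiH, TFA, CH2Cl2, 0 °C → rt
Reagents that add atoms: none
Why: Ionic hydrogenation: TFA ionises the tertiary benzylic alcohol and Et3SiH reduces the cation to the isopropyl group, while the same acid removes the MOM group.

Step 10
Reactants: 16 phenol
Product: 17 tert-butyl[3,6-dimethoxy-4-methyl-2-(propan-2-yl)phenoxy]dimethylsilane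
Conditions: TBSOTf, 2,6-lutidine, CH2Cl2, 0 °C
Reagents that add atoms: tert-butyldimethylsilyl trifluoromethanesulfonate (CC(C)(C)[Si](C)(C)OS(=O)(=O)C(F)(F)F)
Why: Silylation of the hindered phenol with the silyl triflate marks the C12 oxygen as the one to be freed in step 18.

Step 11
Reactants: 17 aryl silyl ether
Product: 18 3-[(tert-butyldimethylsilyl)oxy]-2,5-dimethoxy-6-methyl-4-(propan-2-yl)benzaldehyde
Conditions: Cl2CHOMe, SnCl4, CH2Cl2, −78 → 0 °C; then H2O
Reagents that add atoms: dichloromethyl methyl ether (COC(Cl)Cl); water (O)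
Why: Rieche formylation (Friedel–Crafts type) can only take place at the one unsubstituted ring position, C9, which is activated by its ortho methoxy group.

Step 12
Reactants: 18 benzaldehyde
Product: 19 tert-butyl[3-(dimethoxymethyl)-2,5-dimethoxy-4-methyl-6-(propan-2-yl)phenoxy]dimethylsilane
Conditions: HC(OMe)3, TsOH·H2O (cat.), MeOH, rt
Reagents that add atoms: trimethyl orthoformate (COC(OC)OC)
Why: Acid-catalysed acetalisation with the orthoformate as water scavenger protects the aldehyde for the organometallic step.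

Step 13
Reactants: 19 aryl acetal; 9 dienyl triflate
Product: 23 4-methoxybenzyl (1S)-2-{4-[(tert-butyldimethylsilyl)oxy]-2-formyl-3,6-dimethoxy-5-(propan-2-yl)benzyl}-1-methylcyclohepta-2,4-diene-1-carboxylate, via benzyllithium 20 (not isolated), via benzylzinc bromide 21 (not isolated), via diene acetal 22 (not isolated)
Conditions: s-BuLi, TMEDA, THF, −78 °C; ZnBr2, −78 → 0 °C; 9, Pd(PPh3)4 (5 mol %), THF, 50 °C; then 1 M HCl, THF, 0 °C
Reagents that add atoms: water (O)
Why: Lateral lithiation of the C8 methyl group, directed by the flanking methoxy and acetal oxygens, transmetalation to zinc and Negishi coupling with the dienyl triflate form the C6–C7 bond, and the acidic work-up hydrolyses the acetal.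

Step 14
Reactants: 23 diene aldehyde
Product: 25 4-methoxybenzyl (1S,2S)-2-{4-[(tert-butyldimethylsilyl)oxy]-2-formyl-3,6-dimethoxy-5-(propan-2-yl)benzyl}-2-hydroxy-1-methyl-5-oxocyclohept-3-ene-1-carboxylate (in equilibrium with its cyclic lactol), via endoperoxide 24 (not isolated)
Conditions: O2, tetraphenylporphyrin (cat.), hν (visible), CH2Cl2, −78 °C; then Et3N, 0 °C → rt
Reagents that add atoms: dioxygen (O=O)
Why: [4+2] cycloaddition of singlet oxygen across the cisoid 1,3-diene (C6 to C1, expected anti to the ester on C4) is followed by Kornblum–DeLaMare rearrangement, in which Et3N removes the only bridgehead hydrogen (C1) and the O–O bond breaks to give the C1 ketone and the tertiary C6 alcohol.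

Step 15
Reactants: 25 hydroxy enone aldehyde
Product: 28 tetracyclic diketo ester, 4-methoxybenzyl (4S,5R)-12-[(tert-butyldimethylsilyl)oxy]-11,14-dimethoxy-1,6-dioxoicetexa-8,11,13,10(20)-tetraen-19-oate, via ring-contracted diketo aldehyde 26 (not isolated), via aldol adduct 27 (not isolated)
Conditions: pyrrolidine (0.5 equiv), AcOH (0.5 equiv), PhMe, 80 °C
Reagents that add atoms: none
Why: Proposed new method: pyrrolidine converts the C1 ketone of 25 into a conjugated iminium ion, so that C5 becomes electron-poor, and the C6 hydroxyl then pushes the C4–C6 σ-bond suprafacially onto C5 (vinylogous α-ketol, that is semipinacol-type, 1,2-shift), which expels C6 from the ring as the benzyl ketone, contracts the cycloheptene to ring A and leaves 26 as its C1=C10 enamine. The closest known reaction is the amine-catalysed vinylogous α-ketol rearrangement of β-(1-hydroxycyclobutyl) enones, which expands a strained ring, whereas here the same bond reorganisation is asked to contract an unstrained 4-hydroxycyclohept-2-enone, driven by formation of a ketone from an allylic carbinol and by relief of seven-ring strain. Ring A is thus formed by a 1,2-carbon shift through a three-centre transition state and not by a cyclisation, while ring B is closed when the enamine carbon C10 adds to the aryl aldehyde carbon C20 in a 7-(enolexo)-exo-trig aldol step (27) followed by loss of water, an ordinary amine-mediated aldol condensation that can start only once the shift has turned C10 from an enone α-carbon into an enamine carbon. C4 migrates with retention, so the configuration set in step 3 is carried over; C5 is created on the face on which C4 lies, stays epimerisable next to the C6 ketone and is fixed in step 16, and the C6 stereocentre is erased. The step needs C4 and not the benzylic carbon C7 to migrate (secured by ring contraction being the only strain-relieving path, by the better bridging ability of the fully substituted C4 and by the electron-poor, iminium-bearing aryl group on C7), bond formation at C5 and not at C10 (secured by the iminium ion, whose acceptor site is C5), and a concerted shift without retro-aldol cleavage that would scramble C4 (secured by the non-basic, acetic acid-buffered medium). The alternative aldol through C5 gives a quaternary β-hydroxy ketone that cannot lose water and reverts, so the arylidene ketone 28 is the only irreversible outcome.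

Step 16
Reactants: 28 tetracyclic diketo ester
Product: 30 enol lactone ketone, (4S,5R)-12-[(tert-butyldimethylsilyl)oxy]-11,14-dimethoxy-1-oxoicetexa-6,8,11,13,10(20)-pentaen-19,6-olide, via keto acid 29 (not isolated)
Conditions: TFA, anisole, CH2Cl2, 0 °C; evaporate; then Ac2O, NaOAc, 80 °C
Reagents that add atoms: none
Why: Acidolysis of the PMB ester gives the γ-keto acid, which Ac2O/NaOAc dehydrates through its hydroxy-lactone (pseudo-acid) form to the enol lactone with the styrene-type C6=C7 bond, while C5 equilibrates through the C6 enol and only the cis-fused lactone (C19 and C6 on the same face, hence 5R) can close.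

Step 17
Reactants: 30 enol lactone ketone
Product: 31 (1R,4S,5R)-12-[(tert-butyldimethylsilyl)oxy]-1-hydroxy-11,14-dimethoxyicetexa-6,8,11,13,10(20)-pentaen-19,6-olide
Conditions: NaBH4, CeCl3·7H2O, MeOH/CH2Cl2, −78 °C
Reagents that add atoms: none
Why: Luche 1,2-reduction of the enone should deliver hydride axially to C1 from the face opposite the lactone bridge and give the equatorial (1R) allylic alcohol, with the enol lactone expected to survive at −78 °C.

Step 18
Reactants: 31 allylic alcohol
Product: 33 (1R,4S,5R)-1,12-dihydroxy-11,14-dioxoicetexa-6,8,12,10(20)-tetraen-19,6-olide, via 12-silyloxyquinone 32 (not isolated)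
Conditions: (NH4)2Ce(NO3)6 (2.5 equiv), MeCN/H2O, 0 °C
Reagents that add atoms: water (O)
Why: Oxidative demethylation of the para-dimethoxyarene by (NH4)2Ce(NO3)6 (quinone oxygens from water) gives the 11,14-quinone 32, whose 12-silyloxy group is a vinylogous silyl ester that should hydrolyse in the aqueous acidic medium.

## Compound list

1 | methyl 2-oxocycloheptane-1-carboxylate | COC(=O)C1CCCCCC1=O | starting material
2 | (4-methoxyphenyl)methanol | COc1ccc(CO)cc1 | starting material
3 | 4-methoxybenzyl 2-oxocycloheptane-1-carboxylate | COc1ccc(COC(=O)C2CCCCCC2=O)cc1 | intermediate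
4 | tert-butyl D-valinate | CC(C)[C@@H](N)C(=O)OC(C)(C)C | starting material
5 | 4-methoxybenzyl 2-{[(2R)-1-tert-butoxy-3-methyl-1-oxobutan-2-yl]amino}cyclohept-1-ene-1-carboxylate | COc1ccc(COC(=O)C2=C(N[C@H](C(C)C)C(=O)OC(C)(C)C)CCCCC2)cc1 | intermediate
6 | 4-methoxybenzyl (1S)-2-{[(2R)-1-tert-butoxy-3-methyl-1-oxobutan-2-yl]imino}-1-methylcycloheptane-1-carboxylate | COc1ccc(COC(=O)[C@@]2(C)CCCCCC2=N[C@H](C(C)C)C(=O)OC(C)(C)C)cc1 | intermediate (not isolated)
7 | 4-methoxybenzyl (1S)-1-methyl-2-oxocycloheptane-1-carboxylate | COc1ccc(COC(=O)[C@@]2(C)CCCCCC2=O)cc1 | intermediate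
8 | 4-methoxybenzyl (1S)-1-methyl-2-oxocyclohept-3-ene-1-carboxylate | COc1ccc(COC(=O)[C@@]2(C)CCCC=CC2=O)cc1 | intermediate
9 | 4-methoxybenzyl (1S)-1-methyl-2-(trifluoromethanesulfonyloxy)cyclohepta-2,4-diene-1-carboxylate | COc1ccc(COC(=O)[C@@]2(C)CCC=CC=C2OS(=O)(=O)C(F)(F)F)cc1 | intermediate
10 | 2,5-dimethoxy-4-methylbenzaldehyde | Cc1cc(OC)c(C=O)cc1OC | starting material
11 | 2,5-dimethoxy-4-methylphenyl formate | Cc1cc(OC)c(OC=O)cc1OC | intermediate (not isolated)
12 | 2,5-dimethoxy-4-methylphenol | Cc1cc(OC)c(O)cc1OC | intermediate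
13 | 1,4-dimethoxy-2-(methoxymethoxy)-5-methylbenzene | Cc1cc(OC)c(OCOC)cc1OC | intermediate
14 | [3,6-dimethoxy-2-(methoxymethoxy)-5-methylphenyl]lithium | Cc1cc(OC)c(OCOC)c([Li])c1OC | intermediate (not isolated)
15 | 2-[3,6-dimethoxy-2-(methoxymethoxy)-5-methylphenyl]propan-2-ol | Cc1cc(OC)c(OCOC)c(C(C)(C)O)c1OC | intermediate
16 | 3,6-dimethoxy-4-methyl-2-(propan-2-yl)phenol | Cc1cc(OC)c(O)c(C(C)C)c1OC | intermediate
17 | tert-butyl[3,6-dimethoxy-4-methyl-2-(propan-2-yl)phenoxy]dimethylsilane | Cc1cc(OC)c(O[Si](C)(C)C(C)(C)C)c(C(C)C)c1OC | intermediate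
18 | 3-[(tert-butyldimethylsilyl)oxy]-2,5-dimethoxy-6-methyl-4-(propan-2-yl)benzaldehyde | Cc1c(C=O)c(OC)c(O[Si](C)(C)C(C)(C)C)c(C(C)C)c1OC | intermediate
19 | tert-butyl[3-(dimethoxymethyl)-2,5-dimethoxy-4-methyl-6-(propan-2-yl)phenoxy]dimethylsilane | Cc1c(C(OC)OC)c(OC)c(O[Si](C)(C)C(C)(C)C)c(C(C)C)c1OC | intermediate
20 | benzyllithium from 19 (lithium on the C8 methyl carbon, C7) | [Li]Cc1c(C(OC)OC)c(OC)c(O[Si](C)(C)C(C)(C)C)c(C(C)C)c1OC | intermediate (not isolated)
21 | benzylzinc bromide from 20 | Br[Zn]Cc1c(C(OC)OC)c(OC)c(O[Si](C)(C)C(C)(C)C)c(C(C)C)c1OC | intermediate (not isolated)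
22 | dimethyl acetal of 23 | COc1ccc(COC(=O)[C@@]2(C)CCC=CC=C2Cc2c(C(OC)OC)c(OC)c(O[Si](C)(C)C(C)(C)C)c(C(C)C)c2OC)cc1 | intermediate (not isolated)
23 | 4-methoxybenzyl (1S)-2-{4-[(tert-butyldimethylsilyl)oxy]-2-formyl-3,6-dimethoxy-5-(propan-2-yl)benzyl}-1-methylcyclohepta-2,4-diene-1-carboxylate | COc1ccc(COC(=O)[C@@]2(C)CCC=CC=C2Cc2c(C=O)c(OC)c(O[Si](C)(C)C(C)(C)C)c(C(C)C)c2OC)cc1 | intermediate
24 | endoperoxide of 23 (6,7-dioxabicyclo[3.2.2]non-8-ene; O–O bridge from C6 to C1, cis to the C4 methyl) | COc1ccc(COC(=O)[C@@]2(C)CC[C@@H]3OO[C@@]2(Cc2c(C=O)c(OC)c(O[Si](C)(C)C(C)(C)C)c(C(C)C)c2OC)C=C3)cc1 | intermediate (not isolated)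
25 | 4-methoxybenzyl (1S,2S)-2-{4-[(tert-butyldimethylsilyl)oxy]-2-formyl-3,6-dimethoxy-5-(propan-2-yl)benzyl}-2-hydroxy-1-methyl-5-oxocyclohept-3-ene-1-carboxylate | COc1ccc(COC(=O)[C@@]2(C)CCC(=O)C=C[C@@]2(O)Cc2c(C=O)c(OC)c(O[Si](C)(C)C(C)(C)C)c(C(C)C)c2OC)cc1 | intermediate
26 | ring-contracted diketo aldehyde (cyclohexanone ring A with C6 arylacetyl group on C5; engaged as its C1 enamine) | COc1ccc(COC(=O)[C@@]2(C)CCC(=O)C[C@H]2C(=O)Cc2c(C=O)c(OC)c(O[Si](C)(C)C(C)(C)C)c(C(C)C)c2OC)cc1 | intermediate (not isolated)
27 | aldol adduct (ring B closed, C20 carbinol; C10 and C20 unassigned) | COc1ccc(COC(=O)[C@@]2(C)CCC(=O)C3C(O)c4c(OC)c(O[Si](C)(C)C(C)(C)C)c(C(C)C)c(OC)c4CC(=O)[C@@H]23)cc1 | intermediate (not isolated)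
28 | 4-methoxybenzyl (4S,5R)-12-[(tert-butyldimethylsilyl)oxy]-11,14-dimethoxy-1,6-dioxoicetexa-8,11,13,10(20)-tetraen-19-oate | COc1ccc(COC(=O)[C@@]2(C)CCC(=O)C3=Cc4c(OC)c(O[Si](C)(C)C(C)(C)C)c(C(C)C)c(OC)c4CC(=O)[C@@H]23)cc1 | intermediate
29 | (4S,5R)-12-[(tert-butyldimethylsilyl)oxy]-11,14-dimethoxy-1,6-dioxoicetexa-8,11,13,10(20)-tetraen-19-oic acid | OC(=O)[C@@]1(C)CCC(=O)C2=Cc3c(OC)c(O[Si](C)(C)C(C)(C)C)c(C(C)C)c(OC)c3CC(=O)[C@@H]12 | intermediate (not isolated)
30 | (4S,5R)-12-[(tert-butyldimethylsilyl)oxy]-11,14-dimethoxy-1-oxoicetexa-6,8,11,13,10(20)-pentaen-19,6-olide | COc1c(C(C)C)c(O[Si](C)(C)C(C)(C)C)c(OC)c2c1C=C1OC(=O)[C@@]3(C)CCC(=O)C(=C2)[C@@H]13 | intermediate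
31 | (1R,4S,5R)-12-[(tert-butyldimethylsilyl)oxy]-1-hydroxy-11,14-dimethoxyicetexa-6,8,11,13,10(20)-pentaen-19,6-olide | COc1c(C(C)C)c(O[Si](C)(C)C(C)(C)C)c(OC)c2c1C=C1OC(=O)[C@@]3(C)CC[C@@H](O)C(=C2)[C@@H]13 | intermediate
32 | 12-O-(tert-butyldimethylsilyl) ether of 33 | CC(C)C1=C(O[Si](C)(C)C(C)(C)C)C(=O)C2=C(C=C3OC(=O)[C@@]4(C)CC[C@@H](O)C(=C2)[C@@H]34)C1=O | intermediate (not isolated)
33 | (1R,4S,5R)-1,12-dihydroxy-11,14-dioxoicetexa-6,8,12,10(20)-tetraen-19,6-olide | CC(C)C1=C(O)C(=O)C2=C(C=C3OC(=O)[C@@]4(C)CC[C@@H](O)C(=C2)[C@@H]34)C1=O | target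

## Step count and risks

Total step count: 18. Longest linear sequence: 13 steps (steps 6–12, then 13–18).

Steps most likely to fail:

**Step 15.** The benzylic carbon C7 may migrate instead of C4, the C4–C6 bond may cleave dissociatively (retro-aldol) with loss of configuration at C4, or the rearrangement may not start at all.
Fallback (known chemistry; ring A is still made by contraction of the seven-membered ring, now by a Wolff rearrangement, and the aryl fragment is attached afterwards): it sets out from enone 8. TBSOTf/Et3N gives the silyl dienol ether F1. Singlet oxygen [4+2] across C6/C1 followed by PPh3 gives the γ-hydroxy enone F2 (C1 epimers, both usable). Conjugate reduction with [(Ph3P)CuH]6 (cat.) and PhSiH3 gives the hydroxy ketone F3. Detrifluoroacetylative diazo transfer at C5 (LiN(SiMe3)2, CF3CO2CH2CF3; then MsN3, Et3N, H2O) gives the α-diazo ketone F4. Photolysis (hν, THF) triggers the Wolff ring contraction (C4 moves from C6 to C5 with retention), and the C1 hydroxyl captures the ketene as the bridged γ-lactone F5. One equivalent of benzyllithium 20 at −78 °C opens the lactone to the hydroxy benzyl ketone F6. Dess–Martin periodinane gives the diketone acetal F7. Pyrrolidine/AcOH in wet toluene (acetal hydrolysis and aldol condensation) then returns to the route at 28.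

**Step 13.** Lateral deprotonation may be incomplete or unselective (attack at silicon or at the acetal C–H), and coupling next to the quaternary carbon may be slow.
Fallback (the benzylic zinc reagent is made by insertion into a C–Br bond instead of by deprotonation): it sets out from aldehyde 18. Radical bromination of the C8 methyl group (NBS, AIBN (cat.), PhCF3, 80 °C) gives the benzylic bromide F8. Non-solvolytic acetalisation (MeOSiMe3, Me3SiOTf (cat.), CH2Cl2, −78 °C) gives the bromide acetal F9. Zinc insertion (Zn dust, LiCl, THF) gives the benzylzinc bromide 21, where the route is rejoined within step 13.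

**Step 18.** The electron-rich styrene-type enol lactone or the allylic alcohol may be over-oxidised, or the silyl group may be lost before the arene is oxidised.
Fallback (the order is changed so that the quinone is made before the allylic alcohol exists): it sets out from 30. (NH4)2Ce(NO3)6 in MeCN/H2O gives the hydroxyquinone ketone F10. NaBH4/CeCl3·7H2O at −78 °C then reduces C1, the acidic hydroxyquinone being present as its unreactive anion and any hydroquinone being re-oxidised by air on work-up, to give 33.

## Further compounds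

F1 | step 15 | 4-methoxybenzyl (1S)-2-[(tert-butyldimethylsilyl)oxy]-1-methylcyclohepta-2,4-diene-1-carboxylate | COc1ccc(COC(=O)[C@@]2(C)CCC=CC=C2O[Si](C)(C)C(C)(C)C)cc1
F2 | step 15 | 4-methoxybenzyl (1S)-5-hydroxy-1-methyl-2-oxocyclohept-3-ene-1-carboxylate | COc1ccc(COC(=O)[C@@]2(C)CCC(O)C=CC2=O)cc1
F3 | step 15 | 4-methoxybenzyl (1S)-5-hydroxy-1-methyl-2-oxocycloheptane-1-carboxylate | COc1ccc(COC(=O)[C@@]2(C)CCC(O)CCC2=O)cc1
F4 | step 15 | 4-methoxybenzyl (1S)-3-diazo-5-hydroxy-1-methyl-2-oxocycloheptane-1-carboxylate | COc1ccc(COC(=O)[C@@]2(C)CCC(O)CC(=[N+]=[N-])C2=O)cc1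
F5 | step 15 | bridged lactone, 4-methoxybenzyl 2-methyl-7-oxo-6-oxabicyclo[3.2.1]octane-2-carboxylate (S at the quaternary carbon) | COc1ccc(COC(=O)[C@@]2(C)CCC3CC2C(=O)O3)cc1
F6 | step 15 | hydroxy benzyl ketone (ring A with C1 hydroxyl and C6 arylacetyl group; aldehyde as dimethyl acetal) | COc1ccc(COC(=O)[C@@]2(C)CCC(O)CC2C(=O)Cc2c(C(OC)OC)c(OC)c(O[Si](C)(C)C(C)(C)C)c(C(C)C)c2OC)cc1
F7 | step 15 | dimethyl acetal of diketo aldehyde 26 (C5 unassigned) | COc1ccc(COC(=O)[C@@]2(C)CCC(=O)CC2C(=O)Cc2c(C(OC)OC)c(OC)c(O[Si](C)(C)C(C)(C)C)c(C(C)C)c2OC)cc1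
F8 | step 13 | 2-(bromomethyl)-5-[(tert-butyldimethylsilyl)oxy]-3,6-dimethoxy-4-(propan-2-yl)benzaldehyde | BrCc1c(C=O)c(OC)c(O[Si](C)(C)C(C)(C)C)c(C(C)C)c1OC
F9 | step 13 | dimethyl acetal of F8 | BrCc1c(C(OC)OC)c(OC)c(O[Si](C)(C)C(C)(C)C)c(C(C)C)c1OC
F10 | step 18 | (4S,5R)-12-hydroxy-1,11,14-trioxoicetexa-6,8,12,10(20)-tetraen-19,6-olide | CC(C)C1=C(O)C(=O)C2=C(C=C3OC(=O)[C@@]4(C)CCC(=O)C(=C2)[C@@H]34)C1=O
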